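**Remark on the chemistry:** 3, 12 and all unnumbered reagents are taken as commercial, and an operation telescoped in one flask is counted as one step. The atom mapping used throughout is: formyl carbon of 1 → C3, its 2-OH → O1, its 4-OH → O6, its C5–Br → C5, and the carboxyl carbon of 6 → C2; with this mapping all structures below are mutually consistent.

## Structural features

The target (14) is an achiral 2-arylbenzofuran: a benzo ring (ring A) fused to a furan (ring B), with a 2-hydroxy-4-methoxyphenyl ring (ring C) attached through the C2–C1' bond. Ring B is fully substituted: C2 carries ring C and C3 carries a methoxy group, so C2=C3 is a tetrasubstituted enol ether double bond. Ring A carries a free hydroxyl at C6 and a 3-methylbut-2-enyl (prenyl) group at C5, ortho to each other; ring C carries a free hydroxyl at C2' and a methoxy group at C4'. There is no stereocentre and no stereogenic double bond, so nothing stereochemical has to be set. The fragile parts are the prenyl group next to the C6 phenol (acid closes it to a 2,2-dimethylchroman, and electrophiles and oxidants attack the olefin), the electron-rich 3-methoxyfuran enol ether, and the two free phenols. The real difficulty is the oxygen pattern: of the four phenolic or enolic oxygens only O3 and O4' are methylated, so a late O-methylation cannot be selective and the C3 oxygen must arrive already methylated. The key step exploits the fact that C3 is a benzylic carbon of ring A bearing OMe and C2 is a carboxyl-level carbon bound to O1 and ring C: an α-methoxybenzyl ylide at C3 and an aryl ester carbonyl at C2, tethered through O1, close ring B by Wittig olefination.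

## Logic of the disconnections

**14 ⇒ 13.** The two acyl C–O bonds on O6 and O2' are cut. Both phenols have to be masked during ester formation, ylide chemistry and palladium coupling, and a base-labile acyl group can be removed last without acid. The gain is only in handling, but the forward step must be a mild methanolysis with a non-acidic quench so that the prenyl group does not cyclise onto O6.

**13 ⇒ 11 + 12.** The C5–CH2 bond is cut. The prenyl olefin would not survive the acidic phosphonium and acid chloride chemistry, whereas a bromine atom is inert there and is already at the right carbon in 1. The forward coupling must transfer the allylic group without transposition and under neutral conditions.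

**11 ⇒ 10.** The C2=C3 double bond is cut, opening ring B. This is the strategic cut: both halves become simple oxygenated benzenes joined by an ester, and the C3 methoxy group is already on the ylide carbon. The forward step demands ylide formation with a weak base, closure onto the tethered aroyl carbonyl faster than any loss of phosphine, and no attack on either pivalate. The constitution of 10 is kept; the change in design is that it is made as an isolated single-counter-ion salt, free of acid chloride, and closed in a separate operation.

**10 ⇒ 5 + 8 (through 9).** The ester bond between the future C2 carbonyl and O1 is cut. This separates ring C as a salicylic acid whose phenol is pivaloylated, so that an acid chloride is viable and O2' leaves the route in the same final step as O6. The forward acylation must esterify a phenol next to a phosphonium centre without generating the ylide or the phenoxide in quantity, hence pyridine and low temperature. Acylating before the phosphorus is introduced was rejected as the main order because an ortho-acyloxy benzaldehyde loses its ester readily under acetal-forming conditions.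

**5 ⇒ 2 + 3 (through 4).** The C3–P bond and one C3–OMe bond are cut back to the aldehyde. The aldehyde carbon is converted into an α-methoxy phosphonium carbon by acetalisation and ionisation in the presence of the phosphine acid salt. The forward step relies on the ortho-hydroxyl to stabilise the benzylic oxocarbenium ion, and the labile acetal is therefore not isolated.

**2 ⇒ 1.** The O4–acyl bond is cut. The forward step must distinguish the free, more acidic 4-OH from the hydrogen-bonded 2-OH, which has to stay free for the later ester.

**8 ⇒ 6 (through 7).** The O2–acyl bond is cut. The forward step must end with a free carboxylic acid, so excess acylating agent is used and the mixed anhydride is hydrolysed selectively.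

## Other disconnections considered

**Alternative 1:** Ring A is cut at C4–C5 and C7–C7a and built from acyclic material. In the forward sense KOtBu joins 6-methylhept-5-en-2-one A2 and methyl acrylate A3 by Michael addition and Claisen condensation to give 4-(3-methylbut-2-enyl)cyclohexane-1,3-dione A1, which would be aromatised to 4-(3-methylbut-2-enyl)benzene-1,3-diol A4.
- In its favour: the prenyl–C5 bond comes from a cheap terpene ketone, with no halogen handle, no tin reagent and no question of allyl transposition. On this point it is better than the chosen plan.
- Against it: it builds the one part of the target that can be bought. A4 still lacks the C3 carbon and the whole furan, so formylation and then a furan construction are needed with the acid-sensitive prenyl phenol on board from the start.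
- The Michael addition must occur at the internal methylene and the Claisen condensation at the methyl group; the reverse order would give the 2-prenyl dione. Dehydrogenation of a 1,3-dione next to a trisubstituted olefin risks isomerisation or cyclisation onto the enol.
- Comparison: the individual reactions are as conventional mechanistically as those of the chosen plan, but the sequence would be several steps longer and places the fragile group early instead of late.

**Alternative 2:** Ring A is cut at C4–C5 and C3a–C7a. The forward step is a Diels–Alder reaction of 1-methoxy-7-methyl-1,3-bis(trimethylsilyloxy)octa-1,3,6-triene A6 with the ynone 1-(tert-butyldimethylsilyloxy)-1-[4-methoxy-2-(methoxymethoxy)phenyl]but-3-yn-2-one A7, followed by acidic aromatisation to the aryl ketone A5.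
- In its favour: the polarity of the diene fixes both ring-A oxygens and the prenyl group in one regiocontrolled step, and all carbons of the target are present in A5. On convergence and on regiocontrol of the prenyl position it is equal to or better than the chosen plan, again without bromine or tin.
- Against it: ring B is still open. C2 arrives as a silyl-protected alcohol and C3 as a ketone, so desilylation, closure of O1 onto C2 and enol O-methylation must follow. That methylation would have to spare the free C6 phenol, which calls for further protection.
- The aromatisation needs acid with the prenyl group ortho to a phenol, the methoxymethyl ether needs acid again at the end, and A6 and A7 each require several steps and are moisture- or base-sensitive.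
- Comparison: the cycloaddition is well founded mechanistically, but the oxidation level at C2 and C3 is set less directly than by the Wittig closure, and the total would be roughly twice the step count of the chosen plan.

**Alternative 3:** Ring B is cut at C2–C3 and O1–C2. The ylide from 1-[4-methoxy-2-(methoxymethoxy)benzyl]tetrahydrothiophenium bromide A9 (Cs2CO3, acetonitrile) would add to 5-bromo-2-hydroxy-4-(methoxymethoxy)benzaldehyde A10, and the phenoxide would close onto the ylide carbon to give the trans-dihydrobenzofuranol A8.
- In its favour: two ring bonds form in one mild operation at ambient temperature, and this [4+1] annulation has direct precedent on salicylaldehydes. On security of precedent for the ring-forming event it is better than the chosen plan, and it is equal in convergence and in the late, bromine-based prenylation.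
- Against it: C3 arrives as an alcohol, so oxidation to the benzofuranone A11 and enol O-methylation are needed. The two stereocentres of A8 are created only to be destroyed, and O- versus C-methylation of the doubly activated C2 position of A11 is an added selectivity problem.
- The methoxymethyl ethers require acid at the end, next to the prenyl phenol and the enol ether, and A9 needs its own three- or four-step preparation.
- Comparison: mechanistically both plans use an ylide and the same aldehyde-derived carbon for C3, but the chosen plan delivers C3 at the correct oxidation level with its methyl group and should be three or four steps shorter.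

Key step: step 5

## Route

**Step 1**
Reactants: 1 5-bromo-2,4-dihydroxybenzaldehyde
Product: 2 2-bromo-4-formyl-5-hydroxyphenyl pivalate
Conditions: PivCl (1.05 equiv), Et3N (1.1 equiv), CH2Cl2, −10 °C to rt
Reagents that add atoms: pivaloyl chloride, CC(C)(C)C(Cl)=O
Why: Regioselective phenol acylation: the 4-OH (para to the formyl group, ortho to bromine) is the more acidic and is free, whereas the 2-OH is held in a hydrogen bond to the aldehyde and is hindered, so one equivalent of a bulky acyl chloride should esterify O4 only.

**Step 2**
Reactants: 2 2-bromo-4-formyl-5-hydroxyphenyl pivalate; 3 triphenylphosphine hydrobromide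
Product: 5 {[5-bromo-2-hydroxy-4-(pivaloyloxy)phenyl](methoxy)methyl}triphenylphosphonium bromide (racemic), via dimethyl acetal 4 (not isolated)
Conditions: HC(OMe)3 (3 equiv), MeOH, PPh3·HBr (2 mol %), rt; evaporate; then PPh3·HBr (1.05 equiv), CH2Cl2, rt, concentrate; precipitate with Et2O
Reagents that add atoms: trimethyl orthoformate, COC(OC)OC; methanol, CO
Why: Acid-catalysed acetalisation with the orthoformate as dehydrating agent, then SN1-type substitution of one methoxy group: protonation and loss of methanol give an oxocarbenium ion stabilised by the ortho-hydroxyl group, which triphenylphosphine captures; this is the known preparation of α-alkoxyalkylphosphonium salts from acetals and phosphine acid salts. The new stereocentre is formed racemic and is erased in step 5.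

**Step 3**
Reactants: 6 2-hydroxy-4-methoxybenzoic acid
Product: 8 4-methoxy-2-(pivaloyloxy)benzoic acid, via mixed anhydride 7 (not isolated)
Conditions: PivCl (2.3 equiv), pyridine (4 equiv), DMAP (5 mol %), CH2Cl2, 0 °C to rt; then H2O, THF, rt; aq. HCl work-up
Reagents that add atoms: pivaloyl chloride, CC(C)(C)C(Cl)=O; water, O
Why: Nucleophile-catalysed acylation puts pivaloyl groups on both the phenol and the carboxylate; water then hydrolyses the far more electrophilic mixed anhydride while the hindered aryl pivalate should survive.

**Step 4**
Reactants: 5 {[5-bromo-2-hydroxy-4-(pivaloyloxy)phenyl](methoxy)methyl}triphenylphosphonium bromide (racemic); 8 4-methoxy-2-(pivaloyloxy)benzoic acid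
Product: 10 {[5-bromo-2-(4-methoxy-2-pivaloyloxybenzoyloxy)-4-pivaloyloxyphenyl](methoxy)methyl}triphenylphosphonium bromide (racemic), via acid chloride 9 (not isolated)
Conditions: 8, (COCl)2 (1.2 equiv), DMF (cat.), CH2Cl2, 0 °C to rt, evaporate; then 5, pyridine (3 equiv), CH2Cl2, 0 °C to rt; wash with aq. NaBr; precipitate from CH2Cl2/Et2O
Reagents that add atoms: none
Why: Acid chloride formation through the chloroiminium species from oxalyl chloride and DMF, then pyridine-mediated O-acylation of the phenol; pyridine is too weak to form the ylide or a stoichiometric phenoxide, so neither premature Wittig chemistry nor phenoxide-assisted loss of triphenylphosphine should intervene. The bromide wash restores a single counter-ion.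

**Step 5**
Reactants: 10 {[5-bromo-2-(4-methoxy-2-pivaloyloxybenzoyloxy)-4-pivaloyloxyphenyl](methoxy)methyl}triphenylphosphonium bromide (racemic)
Product: 11 5-bromo-3-methoxy-2-[4-methoxy-2-(pivaloyloxy)phenyl]benzofuran-6-yl pivalate
Conditions: Et3N (3 equiv), toluene, 110 °C
Reagents that add atoms: none
Why: Triethylamine reversibly removes the benzylic proton of 10, which is acidified by the phosphonium group and the acyloxy-substituted ring, to give a semi-stabilised α-methoxybenzylidene phosphorane. The ylide carbon (future C3) adds to the aroyl ester carbonyl (future C2) held three atoms away through O1, a 5-exo-trig closure that forms the C2–C3 bond and ring B; the betaine closes to the oxaphosphetane, which loses triphenylphosphine oxide by syn-cycloreversion and leaves the C2=C3 enol ether, aromatic as the furan. The closest known reaction type is the intramolecular Wittig olefination of esters by ortho-acyloxybenzylidene phosphoranes, which gives 2-aryl- and 2,3-disubstituted benzofurans under the same amine and hot-toluene conditions; the α-methoxy group is a new substituent on that substrate class, and α-alkoxy ylides are established Wittig partners. No stereocentre is formed and the racemic centre of 10 is destroyed. The selectivity needed is attack at the tethered aroyl carbonyl and not at either pivalate: only that carbonyl can be reached through a five-membered transition state, and the pivaloyl carbonyls are remote and shielded by their tert-butyl groups. Because the ylide carbon has no second hydrogen, the O-to-C acyl shift that diverts the parent reaction towards 3-acylbenzofurans cannot lead to a stabilised acyl ylide and can only return to the same betaine; isolated 10 also contains no free acid chloride. Acylation of both ring-A oxygens lowers the tendency of the C–P bond to ionise, so ring closure should outrun loss of triphenylphosphine.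

**Step 6**
Reactants: 11 5-bromo-3-methoxy-2-[4-methoxy-2-(pivaloyloxy)phenyl]benzofuran-6-yl pivalate; 12 tributyl(3-methylbut-2-enyl)stannane
Product: 13 3-methoxy-2-[4-methoxy-2-(pivaloyloxy)phenyl]-5-(3-methylbut-2-enyl)benzofuran-6-yl pivalate
Conditions: Pd(PPh3)4 (5 mol %), DMF, 100 °C
Reagents that add atoms: none
Why: Stille cross-coupling: oxidative addition of zerovalent palladium to the C5–Br bond, transmetalation of the allylic stannane and reductive elimination at the less substituted allyl terminus should give the linear prenyl arene; the neutral medium leaves both pivalates and the enol ether untouched.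

**Step 7**
Reactants: 13 3-methoxy-2-[4-methoxy-2-(pivaloyloxy)phenyl]-5-(3-methylbut-2-enyl)benzofuran-6-yl pivalate
Product: 14 2-(2-hydroxy-4-methoxyphenyl)-3-methoxy-5-(3-methylbut-2-enyl)benzofuran-6-ol
Conditions: NaOMe (3 equiv), MeOH/THF, 0 °C to rt, under argon; aq. NH4Cl quench
Reagents that add atoms: none
Why: Base-mediated transesterification of the two aryl pivalates (phenoxides are good leaving groups even from hindered esters); the methyl ethers, the enol ether and the prenyl group are inert to methoxide, and the buffered quench avoids acid-induced cyclisation of the prenyl group onto O6.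

## Compound list

1 | 5-bromo-2,4-dihydroxybenzaldehyde | O=Cc1cc(Br)c(O)cc1O | starting material
2 | 2-bromo-4-formyl-5-hydroxyphenyl pivalate | CC(C)(C)C(=O)Oc1cc(O)c(C=O)cc1Br | intermediate
3 | triphenylphosphine hydrobromide | [Br-].c1ccc([PH+](c2ccccc2)c2ccccc2)cc1 | starting material
4 | 2-bromo-4-(dimethoxymethyl)-5-hydroxyphenyl pivalate | COC(OC)c1cc(Br)c(OC(=O)C(C)(C)C)cc1O | intermediate
5 | {[5-bromo-2-hydroxy-4-(pivaloyloxy)phenyl](methoxy)methyl}triphenylphosphonium bromide (racemic) | COC(c1cc(Br)c(OC(=O)C(C)(C)C)cc1O)[P+](c1ccccc1)(c1ccccc1)c1ccccc1.[Br-] | intermediate
6 | 2-hydroxy-4-methoxybenzoic acid | COc1ccc(C(=O)O)c(O)c1 | starting material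
7 | 4-methoxy-2-(pivaloyloxy)benzoic pivalic anhydride | COc1ccc(C(=O)OC(=O)C(C)(C)C)c(OC(=O)C(C)(C)C)c1 | intermediate
8 | 4-methoxy-2-(pivaloyloxy)benzoic acid | COc1ccc(C(=O)O)c(OC(=O)C(C)(C)C)c1 | intermediate
9 | 4-methoxy-2-(pivaloyloxy)benzoyl chloride | COc1ccc(C(Cl)=O)c(OC(=O)C(C)(C)C)c1 | intermediate
10 | {[5-bromo-2-(4-methoxy-2-pivaloyloxybenzoyloxy)-4-pivaloyloxyphenyl](methoxy)methyl}triphenylphosphonium bromide (racemic) | COC(c1cc(Br)c(OC(=O)C(C)(C)C)cc1OC(=O)c1ccc(OC)cc1OC(=O)C(C)(C)C)[P+](c1ccccc1)(c1ccccc1)c1ccccc1.[Br-] | intermediate
11 | 5-bromo-3-methoxy-2-[4-methoxy-2-(pivaloyloxy)phenyl]benzofuran-6-yl pivalate | COc1ccc(-c2oc3cc(OC(=O)C(C)(C)C)c(Br)cc3c2OC)c(OC(=O)C(C)(C)C)c1 | intermediate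
12 | tributyl(3-methylbut-2-enyl)stannane | CCCC[Sn](CCCC)(CCCC)CC=C(C)C | starting material
13 | 3-methoxy-2-[4-methoxy-2-(pivaloyloxy)phenyl]-5-(3-methylbut-2-enyl)benzofuran-6-yl pivalate | COc1ccc(-c2oc3cc(OC(=O)C(C)(C)C)c(CC=C(C)C)cc3c2OC)c(OC(=O)C(C)(C)C)c1 | intermediate
14 | 2-(2-hydroxy-4-methoxyphenyl)-3-methoxy-5-(3-methylbut-2-enyl)benzofuran-6-ol | COc1ccc(-c2oc3cc(O)c(CC=C(C)C)cc3c2OC)c(O)c1 | target

## Step count and least certain steps

Total step count: 7. Longest linear sequence: 6 (steps 1, 2, 4, 5, 6, 7).

**Step 5 (key step).** The most likely failure is that closure onto the aroyl carbonyl is slow, because that carbonyl is flanked by an ortho substituent and deactivated by the para-methoxy group. The α-methoxy ylide, or the salt itself, would then be consumed first by heterolysis of the C–P bond or by adventitious hydrolysis. The fallback closes the furan at O1–C2 instead. It sets out from 5 and returns at 11. Compound 5 is deprotonated twice (LiHMDS, 2.1 equiv, THF, −78 °C) and the ylide is condensed with 2-formyl-5-methoxyphenyl pivalate F1, made from commercial 2-hydroxy-4-methoxybenzaldehyde with pivaloyl chloride and triethylamine. This intermolecular Wittig reaction with an aldehyde should give the enol ether 2-bromo-5-hydroxy-4-{1-methoxy-2-[4-methoxy-2-(pivaloyloxy)phenyl]ethenyl}phenyl pivalate F2 as an E/Z mixture. F2 would then be cyclised oxidatively with PhI(OAc)2 in acetonitrile, the known type of closure of ortho-hydroxystilbenes to 2-arylbenzofurans: the trivalent iodine reagent adds to the enol ether at C2, the phenol oxygen displaces iodobenzene there, and loss of the C2 proton gives 11.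

**Step 2.** The ortho-hydroxybenzylic cation may be diverted before triphenylphosphine captures it, by attack of a second phenol (oligomerisation), or the salt may revert towards the aldehyde on isolation. The fallback removes the free phenol before ionisation. It sets out from 2 and returns at 10. Acetal 4 is prepared as in the first half of step 2 but isolated after a basic work-up. Its phenol is acylated with 9 (generated from 8 as in step 4; Et3N, DMAP cat., CH2Cl2, 0 °C) to give 4-bromo-2-(dimethoxymethyl)-5-(pivaloyloxy)phenyl 4-methoxy-2-(pivaloyloxy)benzoate F3. F3 is then ionised with 3 in CH2Cl2 to give 10 directly. The same detour would also serve if acylation of the phosphonium salt in step 4 were troublesome.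

**Step 6.** Allylic transposition during transmetalation or reductive elimination could deliver the 1,1-dimethylallyl isomer, and slow oxidative addition into the electron-rich, ortho-substituted C–Br bond could allow protodebromination. The fallback separates C–C bond formation from the placing of the methyl groups. It sets out from 11 and returns at 13. Stille coupling with allyltributylstannane (Pd(PPh3)4, toluene, 100 °C), where transposition is degenerate, gives 5-allyl-3-methoxy-2-[4-methoxy-2-(pivaloyloxy)phenyl]benzofuran-6-yl pivalate F4. Olefin cross-metathesis of F4 with excess 2-methylbut-2-ene, using the second-generation Grubbs catalyst RuCl2(=CHPh)(PCy3)(H2IMes) in CH2Cl2 at 40 °C, converts the allyl into the prenyl group.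

**Step 7.** Once both phenols are free, the very electron-rich bis-phenoxide may be oxidised by air, or an acidic moment during quench could trigger cyclisation of the prenyl group onto O6. The fallback inverts the order so that the prenylated phenol never meets base or acid. It sets out from 11 and returns at 14. Methanolysis of 11 (NaOMe, MeOH) gives 5-bromo-2-(2-hydroxy-4-methoxyphenyl)-3-methoxybenzofuran-6-ol F5. The free bromophenol F5 is then coupled with 12 under neutral Stille conditions (Pd(PPh3)4 or Pd(P(t-Bu)3)2, DMF, 100 °C) to give 14 as the last operation.

## Further compounds

F1 | step 5 | 2-formyl-5-methoxyphenyl pivalate | COc1ccc(C=O)c(OC(=O)C(C)(C)C)c1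
F2 | step 5 | 2-bromo-5-hydroxy-4-{1-methoxy-2-[4-methoxy-2-(pivaloyloxy)phenyl]ethenyl}phenyl pivalate (E/Z mixture) | COC(=Cc1ccc(OC)cc1OC(=O)C(C)(C)C)c1cc(Br)c(OC(=O)C(C)(C)C)cc1O
F3 | step 2 | 4-bromo-2-(dimethoxymethyl)-5-(pivaloyloxy)phenyl 4-methoxy-2-(pivaloyloxy)benzoate | COc1ccc(C(=O)Oc2cc(OC(=O)C(C)(C)C)c(Br)cc2C(OC)OC)c(OC(=O)C(C)(C)C)c1
F4 | step 6 | 5-allyl-3-methoxy-2-[4-methoxy-2-(pivaloyloxy)phenyl]benzofuran-6-yl pivalate | COc1ccc(-c2oc3cc(OC(=O)C(C)(C)C)c(CC=C)cc3c2OC)c(OC(=O)C(C)(C)C)c1
F5 | step 7 | 5-bromo-2-(2-hydroxy-4-methoxyphenyl)-3-methoxybenzofuran-6-ol | COc1ccc(-c2oc3cc(O)c(Br)cc3c2OC)c(O)c1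
A1 | alternative 1 | 4-(3-methylbut-2-enyl)cyclohexane-1,3-dione (racemic) | O=C1CC(=O)C(CC=C(C)C)CC1
A2 | alternative 1 | 6-methylhept-5-en-2-one | CC(=O)CCC=C(C)C
A3 | alternative 1 | methyl acrylate | C=CC(=O)OC
A4 | alternative 1 | 4-(3-methylbut-2-enyl)benzene-1,3-diol | CC(C)=CCc1ccc(O)cc1O
A5 | alternative 2 | 2-(tert-butyldimethylsilyloxy)-1-[2,4-dihydroxy-5-(3-methylbut-2-enyl)phenyl]-2-[4-methoxy-2-(methoxymethoxy)phenyl]ethan-1-one (racemic) | COCOc1cc(OC)ccc1C(O[Si](C)(C)C(C)(C)C)C(=O)c1cc(CC=C(C)C)c(O)cc1O
A6 | alternative 2 | 1-methoxy-7-methyl-1,3-bis(trimethylsilyloxy)octa-1,3,6-triene (double-bond geometry unspecified) | COC(O[Si](C)(C)C)=CC(O[Si](C)(C)C)=CCC=C(C)C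
A7 | alternative 2 | 1-(tert-butyldimethylsilyloxy)-1-[4-methoxy-2-(methoxymethoxy)phenyl]but-3-yn-2-one (racemic) | C#CC(=O)C(O[Si](C)(C)C(C)(C)C)c1ccc(OC)cc1OCOC
A8 | alternative 3 | trans-5-bromo-6-(methoxymethoxy)-2-[4-methoxy-2-(methoxymethoxy)phenyl]-2,3-dihydrobenzofuran-3-ol (racemic, one enantiomer drawn) | O[C@@H]1[C@@H](c2ccc(OC)cc2OCOC)Oc2cc(OCOC)c(Br)cc21
A9 | alternative 3 | 1-[4-methoxy-2-(methoxymethoxy)benzyl]tetrahydrothiophenium bromide | COCOc1cc(OC)ccc1C[S+]1CCCC1.[Br-]
A10 | alternative 3 | 5-bromo-2-hydroxy-4-(methoxymethoxy)benzaldehyde | COCOc1cc(O)c(C=O)cc1Br
A11 | alternative 3 | 5-bromo-6-(methoxymethoxy)-2-[4-methoxy-2-(methoxymethoxy)phenyl]benzofuran-3(2H)-one (racemic) | COCOc1cc(OC)ccc1C1Oc2cc(OCOC)c(Br)cc2C1=O
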